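The constants below serve violet, teal and blue, which differ in their charge of D.

    Z + J → Z.J (k1 = 4.7 M⁻¹ min⁻¹)
    J + Z.J → J.Z.J (k2 = 1.1 M⁻¹ min⁻¹)
    J + J.Z.J ⇌ G (K3 = 9.5 M⁻¹, k3 = 6.9 M⁻¹ min⁻¹)
    D ⇌ J, rate k4*(cs4 - [J]) while solid is left; crystals form when [J] > cs4 (cs4 = 21 mM, k4 = 0.046 min⁻¹)

all flasks: Z 0.12 M; time 20 min
- violet: D 0.620 M
- teal: D 0.310 M
- blue: D 0.160 M

- as a solid, counted per litre of solution: D
- at the start none of D is in solution
- run time (violet): 20 min

- which of the two there is more of at the end, violet (Z.J / J.Z.J)
- which of the two there is more of at the end, teal (Z.J / J.Z.J)
- which of the two there is more of at the end, blue (Z.J / J.Z.J)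
- how much Z.J is there at the end, in percent of the Z charged: violet
- how much Z.J is there at the end, in percent of the Z charged: teal
- how much Z.J is there at the end, in percent of the Z charged: blue

Two chemists disagree before any run. The first counts equivalents: violet holds 5.17 of D per Z, blue 1.33. She takes the whole charge as dissolved, which makes the loss of Z.J in violet pseudo-first-order, with 13.6 lifetimes of Z.J in the run. So she expects J.Z.J ahead in violet. She expects Z.J ahead in blue, where the first addition is faster than the second by a selectivity factor of 4.27.

The second chemist looks at the solid. D enters solution at the dissolution coefficient times the gap between solubility and c(J), and that gap is widest at zero c(J). He therefore carries the dissolution ceiling, coefficient times solubility times run time, 19.3 mM: the most J that can reach solution in the run. That is less than the smallest charge, just 12.1% of blue's, so he expects the charge to make no difference.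

My own reckoning takes his side and computes only the correction. Z takes up J with a first-order constant of 0.564 min⁻¹, far larger than the dissolution coefficient of 0.046 min⁻¹, so c(J) rests near 1.58 mM, far below the solubility of 21 mM. Dissolving then runs 7.52% under the ceiling. After subtracting the J still in solution, the J taken up comes to 13.6% of the Z charged. That is my figure for violet, teal and blue alike, and it counts J taken up, so J.Z.J claims a little of it.

The forecast gives 13% of Z.J for violet, 13% for teal and 13% for blue, with Z.J, Z.J and Z.J as the larger product, and holds that “the three runs are identical”. Its figure for violet is lower than my 13.6%, but its figure counts Z.J and mine counts J taken up.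

The flask gives Z.J at 13.0%, 13.0% and 13.0% for violet, teal and blue, and the larger product is Z.J, Z.J and Z.J in that order, with J.Z.J at 0.221% in violet. With the limit of solubility of J lifted, so that J also dissolves that much faster, violet minus blue in Z.J comes to −60 percentage points, and that is the region of the first chemist's equivalents. The ceiling lets blue lose 12.1% of its D, and 88.8% stands there at the end. A neighbour of teal charged with 0.78 M of D, 6.50 equiv, may lose 2.47%; it keeps 97.7% of its D and ends with Z.J at 13.0%.

All constants come from no measurement; the run is a simulation.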